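**Strategy.** Everything rests on opening the carbocycle (C5–C10) across the C5–C6 bond. Its homoallylic alcohol motif, C6(OH)–C5(H)–C4(=CH2)–CHO, is the retron of an intramolecular allylboration, and the trans-fused lactone at C7/C8 locks the closing chair. The precursor already contains the lactone and the oxirane: a trans α-methylene-γ-butyrolactone with CH2OH (C6) at C7 and, at C8, the chain C9(O-acyl)–C10(Me)(oxiranyl)–CH=C(CHO)–CH2Bpin of fixed E geometry. Oxidising that CH2OH to the aldehyde triggers closure through a closed transition state that forms C5–C6, sets C5 and C6 (axial 6-OH syn to the C10 methyl), unmasks the exocyclic methylene and delivers the target in the same operation.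

Key step: step 17

Remark (numbering used throughout): C1/C2 = oxirane CH/CH2; C10 = quaternary carbon; C5 = ring CH carrying C4(=CH2)–CHO; C6 = carbinol carbon; C7/C8 = ring-fusion carbons (C8–O of the lactone); C9 = acyloxy carbon; C11–C13 = methylene lactone. TBS = tert-butyldimethylsilyl, Bpin = 4,4,5,5-tetramethyl-1,3,2-dioxaborolan-2-yl.

**Route**

Step 1
Reactants: 1 (E)-2-methylbut-2-enal
Product: 2 tert-butyldimethyl[(2-methylbuta-1,3-dien-1-yl)oxy]silane (E/Z mixture at the enol ether)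
Conditions: TBSOTf, Et3N, Et2O, 0 °C → rt
Reagents that add atoms: tert-butyldimethylsilyl triflate, CC(C)(C)[Si](C)(C)OS(=O)(=O)C(F)(F)F
Why: Silyl dienol ether formation by O-silylation and γ-deprotonation of the enal; the enol ether geometry is irrelevant because that carbon becomes sp3 in step 2.

Step 2
Reactants: 2 silyl dienol ether
Product: 3 (Z)-tert-butyldimethyl{[2-methyl-4-(Bpin)but-2-en-1-yl]oxy}silane
Conditions: Ni(cod)2 (2.5 mol%), PCy3 (2.5 mol%), pinacolborane, PhMe, rt
Reagents that add atoms: pinacolborane, [H]B1OC(C)(C)C(C)(C)O1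
Why: Nickel-catalysed 1,4-hydroboration of a 1,3-diene, in which the s-cis diene on nickel takes H at the oxygenated terminus and boron at the CH2 terminus, so the new trisubstituted alkene should be Z (CH2B cis to CH2OTBS) from either enol ether isomer.

Step 3
Reactants: 3 (Z)-allylboronate; 4 2-[(tert-butyldimethylsilyl)oxy]acetaldehyde
Product: 6 (2S,3S)-1-[(TBS)oxy]-3-{[(TBS)oxy]methyl}-3-methylpent-4-en-2-ol, via O-pinacolboryl ether 5 (not isolated)
Conditions: (S)-TRIP phosphoric acid (5 mol%; the enantiomer that exposes the Si face), 4 Å MS, PhMe, −30 → 0 °C; aq. NaHCO3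
Reagents that add atoms: none
Why: Chiral phosphoric acid-catalysed allylboration through a chair Zimmerman–Traxler transition state, in which the catalyst directs bond formation to the Si face of the aldehyde (C9, S) and the Z geometry of 3 places CH2OTBS syn and methyl anti to the new hydroxyl, fixing the quaternary C10.

Step 4
Reactants: 6 homoallylic alcohol
Product: 7 tert-butyl (2S,3S)-1-[(TBS)oxy]-3-{[(TBS)oxy]methyl}-3-methylpent-4-en-2-yl carbonate
Conditions: Boc2O, DMAP, MeCN, rt
Reagents that add atoms: di-tert-butyl dicarbonate, CC(C)(C)OC(=O)OC(=O)OC(C)(C)C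
Why: DMAP-catalysed carbonate formation on the secondary alcohol installs the internal oxygen nucleophile for step 5.

Step 5
Reactants: 7 tert-butyl carbonate
Product: 8 (4S,5S,6R)-4,5-bis{[(TBS)oxy]methyl}-6-(iodomethyl)-5-methyl-1,3-dioxan-2-one
Conditions: IBr, PhMe, −85 °C; aq. Na2S2O3
Reagents that add atoms: iodine monobromide, IBr
Why: Iodocarbonate cyclisation (6-exo attack of the carbonate carbonyl on the iodonium ion, loss of the tert-butyl group) through a chair with the C9 substituent and the new CH2I equatorial, which should set C1 1,3-syn to C9.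

Step 6
Reactants: 8 cyclic iodocarbonate
Product: 9 (2S,3S)-1,4-bis[(TBS)oxy]-3-methyl-3-[(2R)-oxiran-2-yl]butan-2-ol
Conditions: K2CO3, MeOH, 0 °C → rt
Reagents that add atoms: none
Why: Carbonate methanolysis frees the C1 alkoxide, which closes the oxirane by intramolecular SN2 (3-exo-tet) on the primary iodide with retention at C1 and leaves the C9 hydroxyl free.

Step 7
Reactants: 9 epoxy alcohol; 10 (S)-2-methylbutanoic anhydride
Product: 11 (2S,3R)-1,4-bis[(TBS)oxy]-3-methyl-3-[(2R)-oxiran-2-yl]butan-2-yl (2S)-2-methylbutanoate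
Conditions: DMAP, Et3N, CH2Cl2, rt → 40 °C
Reagents that add atoms: none
Why: DMAP-catalysed acyl transfer (Steglich-type) to the hindered C9 alcohol from the enantiopure anhydride, which brings in the (S)-2-methylbutanoyl stereocentre unchanged.

Step 8
Reactants: 11 bis-silyl ether
Product: 12 (2S,3R)-1,4-dihydroxy-3-methyl-3-[(2R)-oxiran-2-yl]butan-2-yl (2S)-2-methylbutanoate
Conditions: TBAF, AcOH, THF, 0 °C → rt
Reagents that add atoms: none
Why: Fluoride cleavage of both primary silyl ethers, buffered with acetic acid to suppress acyl migration and epoxide opening.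

Step 9
Reactants: 12 diol
Product: 13 (2S,3R)-3-methyl-3-[(2R)-oxiran-2-yl]-1,4-dioxobutan-2-yl (2S)-2-methylbutanoate
Conditions: Dess–Martin periodinane (2.5 equiv), NaHCO3, CH2Cl2, 0 °C → rt; used crude
Reagents that add atoms: none
Why: Dess–Martin oxidation of both primary alcohols under buffered, neutral conditions, where C10 is quaternary and C9 should not epimerise.

Step 10
Reactants: 14 tert-butyldimethyl(prop-2-yn-1-yloxy)silane
Product: 15 methyl 4-[(TBS)oxy]but-2-ynoate
Conditions: n-BuLi, THF, −78 °C; ClCO2Me, −78 → 0 °C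
Reagents that add atoms: methyl chloroformate, COC(=O)Cl
Why: Deprotonation of the terminal alkyne and C-acylation of the lithium acetylide by the chloroformate.

Step 11
Reactants: 15 ynoate
Product: 17 methyl (Z)-4-[(TBS)oxy]-2-[(Bpin)methyl]but-2-enoate, via vinylalane 16 (not isolated)
Conditions: DIBAL-H, HMPA, THF, 0 °C; then ICH2Bpin, 0 °C → rt
Reagents that add atoms: 2-(iodomethyl)-4,4,5,5-tetramethyl-1,3,2-dioxaborolane, ICB1OC(C)(C)C(C)(C)O1
Why: Conjugate hydroalumination of the ynoate (syn addition, H and Al cis) and alkylation of the α-alumino acrylate by the iodomethylboronate with retention, so CH2OTBS should end trans to CH2B (Z).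

Step 12
Reactants: 13 dialdehyde; 17 2-(methoxycarbonyl)allylboronate (1.1 equiv)
Product: 19 lactone aldehyde: (1S,2R)-1-[(2R,3S)-3-{[(TBS)oxy]methyl}-4-methylidene-5-oxooxolan-2-yl]-2-methyl-2-[(2R)-oxiran-2-yl]-3-oxopropyl (2S)-2-methylbutanoate, via O-pinacolboryl hydroxy ester 18 (not isolated)
Conditions: PhMe, 80 °C
Reagents that add atoms: none
Why: Thermal allylboration of the unhindered, more electrophilic α-acyloxy aldehyde through a chair transition state (CH2OTBS trans to CH2B gives the anti adduct, hence the 7,8-trans lactone), with Felkin–Anh/Cornforth attack anti to the C9 acyloxy group setting C8, followed by lactonisation of the borate in situ; the neopentyl C5 aldehyde should be left untouched.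

Step 13
Reactants: 19 lactone aldehyde
Product: 20 E enal: (1S,2R,3E)-1-[(2R,3S)-3-{[(TBS)oxy]methyl}-4-methylidene-5-oxooxolan-2-yl]-2-methyl-2-[(2R)-oxiran-2-yl]-5-oxopent-3-en-1-yl (2S)-2-methylbutanoate
Conditions: Ph3P=CHCHO (1.3 equiv), PhMe, 80 °C
Reagents that add atoms: (triphenylphosphoranylidene)acetaldehyde, O=CC=P(c1ccccc1)(c1ccccc1)c1ccccc1
Why: Wittig olefination of the neopentyl aldehyde with the stabilised formyl ylide should give the E enal.

Step 14
Reactants: 20 enal
Product: 21 Z α-iodoenal: (1S,2R,3Z)-4-iodo analogue of 20 (iodine at C4, cis to C10)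
Conditions: I2, K2CO3, DMAP (20 mol%), THF–H2O, rt
Reagents that add atoms: iodine, II
Why: Amine-catalysed α-iodination of the enal (conjugate addition of DMAP, iodination of the enolate, elimination; Baylis–Hillman-type), which should give the Z α-iodoenal with CHO trans to C10.

Step 15
Reactants: 21 silyl ether
Product: 22 hydroxy iodoenal: (1S,2R,3Z)-1-[(2R,3S)-3-(hydroxymethyl)-4-methylidene-5-oxooxolan-2-yl]-4-iodo-2-methyl-2-[(2R)-oxiran-2-yl]-5-oxopent-3-en-1-yl (2S)-2-methylbutanoate
Conditions: TBAF, AcOH, THF, 0 °C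
Reagents that add atoms: none
Why: Buffered fluoride desilylation frees the C6 carbinol before boron is introduced, because fluoride would activate an allylboronate.

Step 16
Reactants: 22 hydroxy iodoenal
Product: 23 (1S,2R,3E)-4-formyl-1-[(2R,3S)-3-(hydroxymethyl)-4-methylidene-5-oxooxolan-2-yl]-2-methyl-2-[(2R)-oxiran-2-yl]-5-(Bpin)pent-3-en-1-yl (2S)-2-methylbutanoate
Conditions: Zn dust, ICH2Bpin, THF, rt; then 22, Pd(PPh3)4 (5 mol%), THF, rt → 40 °C
Reagents that add atoms: 2-(iodomethyl)-4,4,5,5-tetramethyl-1,3,2-dioxaborolane, ICB1OC(C)(C)C(C)(C)O1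
Why: Negishi cross-coupling of the alkenyl iodide with the (borylmethyl)zinc reagent proceeds with retention of alkene geometry, so CH2Bpin should be cis to C10 (E).

Step 17
Reactants: 23 hydroxy 2-formylallyl boronate
Product: 26 CNP0510523.1 (target), via aldehyde 24 (not isolated), via O-pinacolboryl cyclisation product 25 (not isolated)
Conditions: Dess–Martin periodinane, NaHCO3, CH2Cl2, 0 °C → rt, then 35 °C; aq. NaHCO3/Na2S2O3
Reagents that add atoms: none
Why: Dess–Martin oxidation of the C6 carbinol gives aldehyde 24, whose (E)-2-formylallyl boronate then adds through a closed six-membered boron-to-oxygen (Zimmerman–Traxler-type) transition state, C5 to C6, with allylic transposition that turns CH2–B into the exocyclic methylene. The closest known reaction is the intramolecular allylboration of ω-formyl allylboronates, here with a configurationally stable 2-acyl-substituted boronate. The carbocycle closes in 6-exo-trig mode onto the aldehyde, as a chair trans-fused to the lactone with C7/C8 diequatorial and the C10 methyl and C9 acyloxy group axial. C5 is set by that locked chair (C4 equatorial, H5 axial) and C6 by the alkene geometry: because CH2B is cis to C10, the B–O tether forces the aldehyde oxygen axial, syn to the C10 methyl and cis to the C5 substituent. The step needs chemoselectivity for the aliphatic over the conjugated aldehyde and cyclisation ahead of C7 epimerisation, which the favoured six-membered closure, the quaternary C10 and the buffered base-free medium should secure. Hydrolysis of borate 25 on work-up releases the target.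

**Compound list**

1 | (E)-2-methylbut-2-enal | C/C=C(\C)C=O | starting material
2 | tert-butyldimethyl[(2-methylbuta-1,3-dien-1-yl)oxy]silane (E/Z mixture, 1E drawn) | C=C/C(C)=C/O[Si](C)(C)C(C)(C)C | intermediate
3 | (Z)-tert-butyldimethyl{[2-methyl-4-(Bpin)but-2-en-1-yl]oxy}silane | C/C(=C/CB1OC(C)(C)C(C)(C)O1)CO[Si](C)(C)C(C)(C)C | intermediate
4 | 2-[(tert-butyldimethylsilyl)oxy]acetaldehyde | O=CCO[Si](C)(C)C(C)(C)C | starting material
5 | O-pinacolboryl ether of 6 (not isolated) | CC(C)(C)[Si](C)(C)OC[C@@H](OB1OC(C)(C)C(C)(C)O1)[C@](C)(CO[Si](C)(C)C(C)(C)C)C=C | intermediate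
6 | (2S,3S)-1-[(TBS)oxy]-3-{[(TBS)oxy]methyl}-3-methylpent-4-en-2-ol | CC(C)(C)[Si](C)(C)OC[C@@H](O)[C@](C)(CO[Si](C)(C)C(C)(C)C)C=C | intermediate
7 | tert-butyl (2S,3S)-1-[(TBS)oxy]-3-{[(TBS)oxy]methyl}-3-methylpent-4-en-2-yl carbonate | CC(C)(C)[Si](C)(C)OC[C@@H](OC(=O)OC(C)(C)C)[C@](C)(CO[Si](C)(C)C(C)(C)C)C=C | intermediate
8 | (4S,5S,6R)-4,5-bis{[(TBS)oxy]methyl}-6-(iodomethyl)-5-methyl-1,3-dioxan-2-one | O=C1O[C@@H](CI)[C@@](C)(CO[Si](C)(C)C(C)(C)C)[C@@H](CO[Si](C)(C)C(C)(C)C)O1 | intermediate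
9 | (2S,3S)-1,4-bis[(TBS)oxy]-3-methyl-3-[(2R)-oxiran-2-yl]butan-2-ol | CC(C)(C)[Si](C)(C)OC[C@@H](O)[C@](C)(CO[Si](C)(C)C(C)(C)C)[C@@H]1CO1 | intermediate
10 | (S)-2-methylbutanoic anhydride | CC[C@H](C)C(=O)OC(=O)[C@@H](C)CC | starting material
11 | (2S,3R)-1,4-bis[(TBS)oxy]-3-methyl-3-[(2R)-oxiran-2-yl]butan-2-yl (2S)-2-methylbutanoate | CC(C)(C)[Si](C)(C)OC[C@@H](OC(=O)[C@@H](C)CC)[C@](C)(CO[Si](C)(C)C(C)(C)C)[C@@H]1CO1 | intermediate
12 | (2S,3R)-1,4-dihydroxy-3-methyl-3-[(2R)-oxiran-2-yl]butan-2-yl (2S)-2-methylbutanoate | OC[C@@H](OC(=O)[C@@H](C)CC)[C@](C)(CO)[C@@H]1CO1 | intermediate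
13 | (2S,3R)-3-methyl-3-[(2R)-oxiran-2-yl]-1,4-dioxobutan-2-yl (2S)-2-methylbutanoate | O=C[C@@H](OC(=O)[C@@H](C)CC)[C@](C)(C=O)[C@@H]1CO1 | intermediate
14 | tert-butyldimethyl(prop-2-yn-1-yloxy)silane | C#CCO[Si](C)(C)C(C)(C)C | starting material
15 | methyl 4-[(TBS)oxy]but-2-ynoate | COC(=O)C#CCO[Si](C)(C)C(C)(C)C | intermediate
16 | methyl (E)-2-(diisobutylalumanyl)-4-[(TBS)oxy]but-2-enoate (Al cis to H; not isolated) | COC(=O)/C([Al](CC(C)C)CC(C)C)=C\CO[Si](C)(C)C(C)(C)C | intermediate
17 | methyl (Z)-4-[(TBS)oxy]-2-[(Bpin)methyl]but-2-enoate | COC(=O)/C(CB1OC(C)(C)C(C)(C)O1)=C\CO[Si](C)(C)C(C)(C)C | intermediate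
18 | O-pinacolboryl γ-hydroxy α-methylene ester, open-chain precursor of 19 (not isolated) | COC(=O)C(=C)[C@@H](CO[Si](C)(C)C(C)(C)C)[C@@H](OB1OC(C)(C)C(C)(C)O1)[C@@H](OC(=O)[C@@H](C)CC)[C@](C)(C=O)[C@@H]2CO2 | intermediate
19 | (1S,2R)-1-[(2R,3S)-3-{[(TBS)oxy]methyl}-4-methylidene-5-oxooxolan-2-yl]-2-methyl-2-[(2R)-oxiran-2-yl]-3-oxopropyl (2S)-2-methylbutanoate | C=C1C(=O)O[C@H]([C@@H]1CO[Si](C)(C)C(C)(C)C)[C@@H](OC(=O)[C@@H](C)CC)[C@](C)(C=O)[C@@H]2CO2 | intermediate
20 | (1S,2R,3E)-1-[(2R,3S)-3-{[(TBS)oxy]methyl}-4-methylidene-5-oxooxolan-2-yl]-2-methyl-2-[(2R)-oxiran-2-yl]-5-oxopent-3-en-1-yl (2S)-2-methylbutanoate | C=C1C(=O)O[C@H]([C@@H]1CO[Si](C)(C)C(C)(C)C)[C@@H](OC(=O)[C@@H](C)CC)[C@](C)(/C=C/C=O)[C@@H]2CO2 | intermediate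
21 | (1S,2R,3Z)-4-iodo analogue of 20 (I cis to C10) | C=C1C(=O)O[C@H]([C@@H]1CO[Si](C)(C)C(C)(C)C)[C@@H](OC(=O)[C@@H](C)CC)[C@](C)(/C=C(\I)C=O)[C@@H]2CO2 | intermediate
22 | (1S,2R,3Z)-1-[(2R,3S)-3-(hydroxymethyl)-4-methylidene-5-oxooxolan-2-yl]-4-iodo-2-methyl-2-[(2R)-oxiran-2-yl]-5-oxopent-3-en-1-yl (2S)-2-methylbutanoate | C=C1C(=O)O[C@H]([C@@H]1CO)[C@@H](OC(=O)[C@@H](C)CC)[C@](C)(/C=C(\I)C=O)[C@@H]2CO2 | intermediate
23 | (1S,2R,3E)-4-formyl-1-[(2R,3S)-3-(hydroxymethyl)-4-methylidene-5-oxooxolan-2-yl]-2-methyl-2-[(2R)-oxiran-2-yl]-5-(Bpin)pent-3-en-1-yl (2S)-2-methylbutanoate | C=C1C(=O)O[C@H]([C@@H]1CO)[C@@H](OC(=O)[C@@H](C)CC)[C@](C)(/C=C(\CB3OC(C)(C)C(C)(C)O3)C=O)[C@@H]2CO2 | intermediate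
24 | (1S,2R,3E)-4-formyl-1-[(2R,3R)-3-formyl-4-methylidene-5-oxooxolan-2-yl]-2-methyl-2-[(2R)-oxiran-2-yl]-5-(Bpin)pent-3-en-1-yl (2S)-2-methylbutanoate (not isolated) | C=C1C(=O)O[C@H]([C@@H]1C=O)[C@@H](OC(=O)[C@@H](C)CC)[C@](C)(/C=C(\CB3OC(C)(C)C(C)(C)O3)C=O)[C@@H]2CO2 | intermediate
25 | O-pinacolboryl ether of 26 at O6 (not isolated) | C=C1C(=O)O[C@@H]2[C@@H]1[C@@H](OB3OC(C)(C)C(C)(C)O3)[C@@H](C(=C)C=O)[C@](C)([C@@H]1CO1)[C@@H]2OC(=O)[C@@H](C)CC | intermediate
26 | CNP0510523.1: (1R,5R,6S,7S,8R,9S,10R)-1,2-epoxy-6β-hydroxy-9α-[(2S)-2-methylbutanoyloxy]-15-oxoelema-3,11(13)-dien-12,8α-olide | C=C1C(=O)O[C@@H]2[C@@H]1[C@@H](O)[C@@H](C(=C)C=O)[C@](C)([C@@H]1CO1)[C@@H]2OC(=O)[C@@H](C)CC | target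

**Totals.** 17 steps in all; longest linear sequence 15 steps (steps 1–9 and 12–17; steps 10–11 make the side fragment 17).

**Steps most likely to fail**

1. Step 17 (key step). The closed chair must place the aldehyde oxygen axial, 1,3-syn to the axial C10 methyl. The cyclisation may therefore be slow and leak through a boat-like transition state to the C6 epimer, or be overtaken by enolisation at C7. The fallback sets out from 23 and comes back at 26, and corrects C6 by substrate-controlled reduction instead of by the transition state. The cyclisation is run as before; if the 6-epimeric carbinol F1 forms, it is oxidised with Dess–Martin periodinane to the 6-oxo enal F2. Luche reduction (NaBH4, CeCl3, MeOH, −78 °C) then reduces ketone and enal 1,2-, with hydride entering C6 equatorially, away from the axial C10 methyl, to give the 6β,15-diol F3. MnO2 oxidises only the primary allylic alcohol of F3 and should give 26.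

2. Step 12. Discrimination between the two aldehydes of 13 may be incomplete during the long heating that the sluggish 2-alkoxycarbonyl allylboronate needs, so the neopentyl C5 aldehyde may also be consumed. The fallback sets out from 12 and comes back at 19, and differentiates the two carbons at the alcohol stage. TEMPO/PhI(OAc)2 oxidises only the unhindered C8 carbinol of 12 to the hydroxy aldehyde F4 (in equilibrium with its five-membered lactol). Allylboration of F4 with 17 (PhMe, 80 °C) gives the hydroxymethyl lactone F5, and Dess–Martin oxidation of F5 gives 19.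

3. Step 16. The free α-iodoenal and primary alcohol may be lost to side reactions during the organozinc coupling (protonolysis of the zinc reagent, slow oxidative addition, intermolecular allylboration of the enal by the product). The fallback sets out from 22 and comes back at 24, and lowers the oxidation level for the coupling. Luche reduction of 22 gives the iodo diol F6, and Negishi coupling of F6 with the (borylmethyl)zinc reagent gives the diol allylboronate F7, which carries no electrophilic carbonyl. Dess–Martin oxidation of both primary alcohols of F7 then generates 24 in the flask, which closes to 26 as in step 17.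

**Further compounds**

F1 | step 17 | 6-epimer of 26 (6α-OH) | C=C1C(=O)O[C@@H]2[C@@H]1[C@H](O)[C@@H](C(=C)C=O)[C@](C)([C@@H]1CO1)[C@@H]2OC(=O)[C@@H](C)CC
F2 | step 17 | 6-oxo enal (6-dehydro-26) | C=C1C(=O)O[C@@H]2[C@@H]1C(=O)[C@@H](C(=C)C=O)[C@](C)([C@@H]1CO1)[C@@H]2OC(=O)[C@@H](C)CC
F3 | step 17 | 6β,15-diol (15-alcohol of 26) | C=C1C(=O)O[C@@H]2[C@@H]1[C@@H](O)[C@@H](C(=C)CO)[C@](C)([C@@H]1CO1)[C@@H]2OC(=O)[C@@H](C)CC
F4 | step 12 | (2S,3R)-4-hydroxy-3-methyl-3-[(2R)-oxiran-2-yl]-1-oxobutan-2-yl (2S)-2-methylbutanoate | O=C[C@@H](OC(=O)[C@@H](C)CC)[C@](C)(CO)[C@@H]1CO1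
F5 | step 12 | C5 primary alcohol corresponding to 19 | C=C1C(=O)O[C@H]([C@@H]1CO[Si](C)(C)C(C)(C)C)[C@@H](OC(=O)[C@@H](C)CC)[C@](C)(CO)[C@@H]2CO2
F6 | step 16 | (Z)-iodo diol (C15 alcohol of 22) | C=C1C(=O)O[C@H]([C@@H]1CO)[C@@H](OC(=O)[C@@H](C)CC)[C@](C)(/C=C(\I)CO)[C@@H]2CO2
F7 | step 16 | (E)-diol allylboronate (C15 alcohol of 23) | C=C1C(=O)O[C@H]([C@@H]1CO)[C@@H](OC(=O)[C@@H](C)CC)[C@](C)(/C=C(\CB3OC(C)(C)C(C)(C)O3)CO)[C@@H]2CO2
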